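**Plan**
Retrosynthesis: the five aryl methyl ethers and a silyl placeholder at C2 come off first; the genistein pyranone is then cut at C4–C3 and O1–C2, and the biaryl bond (genistein C8–daidzein C3′) is cut last.
Enabling feature: in the genistein unit C4 stands ortho to O1 on ring A, so a 3-aryl salicylaldehyde supplies C4 (as CHO) and O1 (as OH) together, while C3 and C2 are the two carbons of an anisyl silyl alkyne.
Forward: the daidzein pyranone is built first from resorcinol and an arylacetic acid, its aryl bromide is borylated and joined to an iodosalicylaldehyde by Suzuki coupling, and the genistein pyranone is closed last by rhodium-catalysed aldehyde C–H annulation.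
Finish: protodesilylation at C2, then global demethylation.
Stereochemistry: the target has no stereocenter, so nothing has to be set or preserved.

Key step: step 6

Remark: the target SMILES carries no stereodescriptor, and the C8–C3′ biaryl axis, flanked by three small ortho substituents, is taken as freely rotating.

**Step 1**
Reactants: 1 2-hydroxy-4,6-dimethoxybenzaldehyde
Product: 2 2-hydroxy-3-iodo-4,6-dimethoxybenzaldehyde
Conditions: NIS, TFA (cat.), MeCN, 0 °C to rt
Reagents that add atoms: N-iodosuccinimide, O=C1CCC(=O)N1I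
Why: Electrophilic aromatic iodination of an activated phenol should go to C3, ortho to the free hydroxyl and para to the 6-methoxy group, rather than to C5 between two methoxy groups, as is usual for halogenation of 2-hydroxy-4,6-dimethoxyaryl carbonyl compounds.

**Step 2**
Reactants: 3 resorcinol; 4 3-bromo-4-methoxyphenylacetic acid
Product: 6 3-(3-bromo-4-methoxyphenyl)-7-hydroxy-4H-chromen-4-one, via deoxybenzoin 5 (not isolated)
Conditions: BF3·OEt2 (as solvent), 85 °C; then DMF, MsCl, 70 °C
Reagents that add atoms: N,N-dimethylformamide, CN(C)C=O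
Why: Friedel–Crafts acylation of resorcinol by the arylacetic acid gives the 2,4-dihydroxydeoxybenzoin, and the Vilsmeier-type reagent from DMF and MsCl then adds the C2 carbon at the activated methylene and closes the pyranone in the same pot, the standard deoxybenzoin route to 7-hydroxyisoflavones.

**Step 3**
Reactants: 6 3-(3-bromo-4-methoxyphenyl)-7-hydroxy-4H-chromen-4-one
Product: 7 3-(3-bromo-4-methoxyphenyl)-7-methoxy-4H-chromen-4-one
Conditions: MeI, K2CO3, acetone, reflux
Reagents that add atoms: iodomethane, CI
Why: Williamson O-methylation of the acidic 7-hydroxyl proceeds under carbonate conditions that leave the pyranone and the aryl bromide untouched.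

**Step 4**
Reactants: 7 3-(3-bromo-4-methoxyphenyl)-7-methoxy-4H-chromen-4-one
Product: 8 7-methoxy-3-[4-methoxy-3-(4,4,5,5-tetramethyl-1,3,2-dioxaborolan-2-yl)phenyl]-4H-chromen-4-one
Conditions: B2pin2, Pd(dppf)Cl2 (cat.), KOAc, 1,4-dioxane, 90 °C
Reagents that add atoms: bis(pinacolato)diboron, CC1(C)OB(OC1(C)C)B1OC(C)(C)C(C)(C)O1
Why: Miyaura borylation, in which zerovalent palladium inserts into the aryl bromide and acetate assists transmetalation from B2pin2, uses a base too weak to open the pyranone or to trigger biaryl homocoupling.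

**Step 5**
Reactants: 2 2-hydroxy-3-iodo-4,6-dimethoxybenzaldehyde; 8 7-methoxy-3-[4-methoxy-3-(4,4,5,5-tetramethyl-1,3,2-dioxaborolan-2-yl)phenyl]-4H-chromen-4-one
Product: 9 2-hydroxy-4,6-dimethoxy-3-[2-methoxy-5-(7-methoxy-4-oxo-4H-chromen-3-yl)phenyl]benzaldehyde
Conditions: Pd(OAc)2 (cat.), SPhos, K3PO4, 1,4-dioxane/H2O, 85 °C
Reagents that add atoms: none
Why: Suzuki–Miyaura coupling with the electron-rich biaryl phosphine SPhos is suited to a tri-ortho-substituted biaryl, and free ortho-iodophenols of the acylphloroglucinol type are competent partners without protection.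

**Step 6**
Reactants: 9 2-hydroxy-4,6-dimethoxy-3-[2-methoxy-5-(7-methoxy-4-oxo-4H-chromen-3-yl)phenyl]benzaldehyde; 10 4-[(trimethylsilyl)ethynyl]anisole
Product: 11 5,7-dimethoxy-8-[2-methoxy-5-(7-methoxy-4-oxo-4H-chromen-3-yl)phenyl]-3-(4-methoxyphenyl)-2-(trimethylsilyl)-4H-chromen-4-one
Conditions: [Cp*Rh(MeCN)3](SbF6)2 (cat.), Cu(OAc)2 (2.2 equiv), 1,2-dichloroethane, 80 °C
Reagents that add atoms: none
Why: Proposed new method: the phenoxide of 9 binds the cationic Cp*Rh catalyst (trivalent rhodium) and delivers it to the aldehyde C–H bond, the resulting five-membered acyl rhodacycle inserts 10 to give a seven-membered oxarhodacycle, C–O reductive elimination releases the chromone, and Cu(OAc)2 returns monovalent rhodium to the trivalent state. The closest known reaction type is the rhodium-catalysed oxidative annulation of salicylaldehydes with internal alkynes to 2,3-disubstituted chromones; an aryl silyl alkyne has not been shown in it, and its orientation is inferred from Larock-type heteroannulations, in which silicon ends on the carbon bound to the metal. The one new ring, the pyranone of the genistein unit, closes as a formal oxidative [4+2] annulation, C4–C3 by migratory insertion and O1–C2 by reductive elimination from the seven-membered metallacycle. No stereocenter is formed. The step needs regioselective insertion with the acyl carbon bonding to the anisyl-bearing alkyne carbon, which the bulky trimethylsilyl group should secure by avoiding the short forming C–C bond and by stabilising the carbon that stays on rhodium, so that silicon arrives at C2 as a removable stand-in for hydrogen. Site selectivity for the aldehyde C–H bond over arene C–H bonds near the daidzein carbonyl rests on the anionic phenoxide outcompeting the neutral ketone as directing group, and the silver-free catalyst is chosen to leave the C(sp)–Si bond of 10 intact.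

**Step 7**
Reactants: 11 5,7-dimethoxy-8-[2-methoxy-5-(7-methoxy-4-oxo-4H-chromen-3-yl)phenyl]-3-(4-methoxyphenyl)-2-(trimethylsilyl)-4H-chromen-4-one
Product: 12 5,7-dimethoxy-8-[2-methoxy-5-(7-methoxy-4-oxo-4H-chromen-3-yl)phenyl]-3-(4-methoxyphenyl)-4H-chromen-4-one
Conditions: TBAF, AcOH, THF, 0 °C to rt
Reagents that add atoms: none
Why: Fluoride-induced protodesilylation, in which fluoride attacks silicon and AcOH protonates the oxygen-bearing sp2 carbon C2, should be easy for a silyl group on a heteroaryl-type carbon, and the acetic acid buffer keeps both pyranones from base-induced ring opening.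

**Step 8**
Reactants: 12 5,7-dimethoxy-8-[2-methoxy-5-(7-methoxy-4-oxo-4H-chromen-3-yl)phenyl]-3-(4-methoxyphenyl)-4H-chromen-4-one
Product: 13 5,7-dihydroxy-8-[2-hydroxy-5-(7-hydroxy-4-oxo-4H-chromen-3-yl)phenyl]-3-(4-hydroxyphenyl)-4H-chromen-4-one
Conditions: BBr3 (excess), CH2Cl2, −78 °C to rt; then MeOH/H2O
Reagents that add atoms: none
Why: Lewis-acid cleavage of aryl methyl ethers by BBr3 is standard for polymethoxy isoflavones and biflavonoids, and holding the mixture at or below room temperature should avoid the acid-induced Wessely–Moser ring opening that could move the aryl group from C8 to C6.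

**Compound list**
1 | 2-hydroxy-4,6-dimethoxybenzaldehyde (4,6-dimethoxysalicylaldehyde) | COc1cc(O)c(C=O)c(OC)c1 | starting material
2 | 2-hydroxy-3-iodo-4,6-dimethoxybenzaldehyde | COc1cc(OC)c(I)c(O)c1C=O | intermediate
3 | resorcinol | Oc1cccc(O)c1 | starting material
4 | 3-bromo-4-methoxyphenylacetic acid | COc1ccc(CC(=O)O)cc1Br | starting material
5 | 2-(3-bromo-4-methoxyphenyl)-1-(2,4-dihydroxyphenyl)ethanone (deoxybenzoin) | COc1ccc(CC(=O)c2ccc(O)cc2O)cc1Br | intermediate
6 | 3-(3-bromo-4-methoxyphenyl)-7-hydroxy-4H-chromen-4-one | COc1ccc(-c2coc3cc(O)ccc3c2=O)cc1Br | intermediate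
7 | 3-(3-bromo-4-methoxyphenyl)-7-methoxy-4H-chromen-4-one | COc1ccc(-c2coc3cc(OC)ccc3c2=O)cc1Br | intermediate
8 | 7-methoxy-3-[4-methoxy-3-(4,4,5,5-tetramethyl-1,3,2-dioxaborolan-2-yl)phenyl]-4H-chromen-4-one | COc1ccc(-c2coc3cc(OC)ccc3c2=O)cc1B1OC(C)(C)C(C)(C)O1 | intermediate
9 | 2-hydroxy-4,6-dimethoxy-3-[2-methoxy-5-(7-methoxy-4-oxo-4H-chromen-3-yl)phenyl]benzaldehyde | COc1cc(OC)c(-c2cc(-c3coc4cc(OC)ccc4c3=O)ccc2OC)c(O)c1C=O | intermediate
10 | 4-[(trimethylsilyl)ethynyl]anisole | COc1ccc(C#C[Si](C)(C)C)cc1 | starting material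
11 | 5,7-dimethoxy-8-[2-methoxy-5-(7-methoxy-4-oxo-4H-chromen-3-yl)phenyl]-3-(4-methoxyphenyl)-2-(trimethylsilyl)-4H-chromen-4-one | COc1ccc(-c2c([Si](C)(C)C)oc3c(-c4cc(-c5coc6cc(OC)ccc6c5=O)ccc4OC)c(OC)cc(OC)c3c2=O)cc1 | intermediate
12 | 5,7-dimethoxy-8-[2-methoxy-5-(7-methoxy-4-oxo-4H-chromen-3-yl)phenyl]-3-(4-methoxyphenyl)-4H-chromen-4-one | COc1ccc(-c2coc3c(-c4cc(-c5coc6cc(OC)ccc6c5=O)ccc4OC)c(OC)cc(OC)c3c2=O)cc1 | intermediate
13 | 5,7-dihydroxy-8-[2-hydroxy-5-(7-hydroxy-4-oxo-4H-chromen-3-yl)phenyl]-3-(4-hydroxyphenyl)-4H-chromen-4-one | O=c1c(-c2ccc(O)c(-c3c(O)cc(O)c4c(=O)c(-c5ccc(O)cc5)coc34)c2)coc2cc(O)ccc12 | target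

**Step count**
Total: 8 steps. Longest linear sequence: 7 steps (steps 2 to 8, from resorcinol and 4).

**Steps most likely to fail**

Step 6 (rhodium annulation). Three processes could defeat it:
- insertion of the alkyne in the reverse orientation, with the anisyl group next to rhodium;
- loss of silicon from the alkyne before insertion, followed by oxidative alkyne homocoupling;
- sluggish C–H activation at the crowded phenoxide.

The fallback builds the genistein pyranone by the classical deoxybenzoin sequence. It sets out from 2, because a Grignard reagent would not distinguish the aldehyde of 9 from its chromone. Addition of 4-methoxybenzylmagnesium chloride (excess, THF, −20 °C) gives racemic 2-[1-hydroxy-2-(4-methoxyphenyl)ethyl]-6-iodo-3,5-dimethoxyphenol F1. MnO2 in CH2Cl2 oxidises the benzylic alcohol to 1-(2-hydroxy-3-iodo-4,6-dimethoxyphenyl)-2-(4-methoxyphenyl)ethanone F2. Suzuki coupling with 8 under the conditions of step 5 gives 1-{2-hydroxy-4,6-dimethoxy-3-[2-methoxy-5-(7-methoxy-4-oxo-4H-chromen-3-yl)phenyl]phenyl}-2-(4-methoxyphenyl)ethanone F3. N,N-Dimethylformamide dimethyl acetal in toluene at 100 °C then closes the pyranone, and the route is rejoined at 12.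

Step 5 (Suzuki coupling). Oxidative addition into the electron-rich, phenoxide-bearing, doubly ortho-substituted iodide may be slow. Protodeboronation of 8, hydrodeiodination of 2 or base-induced opening of the pyranone could then take over. The fallback moves the coupling behind the annulation and sets out from 2 and 10. Under the conditions of step 6 they should give 8-iodo-5,7-dimethoxy-3-(4-methoxyphenyl)-2-(trimethylsilyl)-4H-chromen-4-one F4. This iodide has no free phenoxide or aldehyde and belongs to the 8-iodo-5,7-dimethoxychromone type that is an established Suzuki partner for 3′-boronates. Coupling with 8 (Pd(PPh3)4, K3PO4, DMF/H2O, 90 °C) comes back to the route at 11; any loss of silicon under the basic conditions would give 12 directly.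

Step 1 (iodination). Attack of the iodinating agent at C5, para to the free hydroxyl, or a second iodination would carry the wrong substitution pattern through to a 6-linked isomer. The site of iodination in 2 should be checked by NOE before it is used. The fallback defers iodination until the phenol has become the pyranone oxygen, and sets out from 1 and 10. Annulation under the conditions of step 6 gives 5,7-dimethoxy-3-(4-methoxyphenyl)-2-(trimethylsilyl)-4H-chromen-4-one F5. TBAF/AcOH in THF gives 5,7-dimethoxy-3-(4-methoxyphenyl)-4H-chromen-4-one F6. Iodination (NIS, TFA, MeCN) gives 8-iodo-5,7-dimethoxy-3-(4-methoxyphenyl)-4H-chromen-4-one F7. No free hydroxyl is left to direct attack para to itself, and fully methylated 5,7-dioxygenated chromones are known to be halogenated at C8. Suzuki coupling of this iodide with 8 (Pd(PPh3)4, K3PO4, DMF/H2O, 90 °C) comes back to the route at 12.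

**Further compounds**
F1 | step 6 | 2-[1-hydroxy-2-(4-methoxyphenyl)ethyl]-6-iodo-3,5-dimethoxyphenol (racemic) | COc1ccc(CC(O)c2c(O)c(I)c(OC)cc2OC)cc1
F2 | step 6 | 1-(2-hydroxy-3-iodo-4,6-dimethoxyphenyl)-2-(4-methoxyphenyl)ethanone | COc1ccc(CC(=O)c2c(O)c(I)c(OC)cc2OC)cc1
F3 | step 6 | 1-{2-hydroxy-4,6-dimethoxy-3-[2-methoxy-5-(7-methoxy-4-oxo-4H-chromen-3-yl)phenyl]phenyl}-2-(4-methoxyphenyl)ethanone | COc1ccc(CC(=O)c2c(O)c(-c3cc(-c4coc5cc(OC)ccc5c4=O)ccc3OC)c(OC)cc2OC)cc1
F4 | step 5 | 8-iodo-5,7-dimethoxy-3-(4-methoxyphenyl)-2-(trimethylsilyl)-4H-chromen-4-one | COc1ccc(-c2c([Si](C)(C)C)oc3c(I)c(OC)cc(OC)c3c2=O)cc1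
F5 | step 1 | 5,7-dimethoxy-3-(4-methoxyphenyl)-2-(trimethylsilyl)-4H-chromen-4-one | COc1ccc(-c2c([Si](C)(C)C)oc3cc(OC)cc(OC)c3c2=O)cc1
F6 | step 1 | 5,7-dimethoxy-3-(4-methoxyphenyl)-4H-chromen-4-one | COc1ccc(-c2coc3cc(OC)cc(OC)c3c2=O)cc1
F7 | step 1 | 8-iodo-5,7-dimethoxy-3-(4-methoxyphenyl)-4H-chromen-4-one | COc1ccc(-c2coc3c(I)c(OC)cc(OC)c3c2=O)cc1
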